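**Plan**
- Retrosynthesis: after removal of the silyl and benzyl groups, ring A is cut at C1–C2 and C3–C4. Its ester carbon C1 lies between a methoxy carbon (C2) and an aryloxy carbon (C6), so C1, C6, C5, C4 can come from C3–C6 of a 4-aryloxy-2-pyranone-3-carboxylate and C2/C3 from the two sp carbons of a 1-methoxyalkyne that already holds the carbinol carbon.
- Further cuts: the aryl–O bond at C4 of the pyranone (tosylate 12 plus ring B phenol 6), the pyranone lactone (dibenzyl malonate plus 3-ethoxyacryloyl chloride), and the bond between the alkyne and the carbonyl carbon (amide 16 plus lithium methoxyacetylide).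
- Forward: ring B phenol from creosol (steps 1–5); the pyranone ring closes by lactonisation and takes ring B by addition–elimination (steps 6–9); the alkyne is built in steps 10–14; ring A forms last by cycloaddition and loss of CO2 (step 15); two deprotections follow.
- Stereochemistry: the only stereocenter (R) is set by asymmetric transfer hydrogenation of ynone 20 with the (R,R)-configured ruthenium catalyst and is carried through as a TBS ether.
- The acid is carried as a benzyl ester so that the hindered 2,6-disubstituted benzoate is freed by hydrogenolysis together with the aryl benzyl ether.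

Key step: step 15

Assumption: tautomeric compounds 9, 10 and 11 are each written as one tautomer, and 23 is taken to form as two bridgehead diastereomers that converge on aromatisation.

**Route**

Step 1
Reactants: 1 2-methoxy-4-methylphenol (creosol)
Product: 2 2-hydroxy-3-methoxy-5-methylbenzaldehyde
Conditions: (CH2O)n, MgCl2, Et3N, MeCN, reflux; aq. HCl
Reagents that add atoms: paraformaldehyde (formaldehyde source), C=O
Why: Magnesium phenoxide-directed ortho-formylation (Casnati–Skattebøl reaction) can only reach the one free position ortho to the hydroxyl, the other being occupied by the methoxy group.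

Step 2
Reactants: 2 2-hydroxy-3-methoxy-5-methylbenzaldehyde
Product: 3 2,3-dihydroxy-5-methylbenzaldehyde
Conditions: BBr3, CH2Cl2, −78 → 0 °C; H2O
Reagents that add atoms: none
Why: Lewis acid demethylation of an aryl methyl ether (boron–oxygen complexation, then SN2 loss of bromomethane) is standard for o-vanillin-type aldehydes and leaves the formyl group intact after aqueous work-up.

Step 3
Reactants: 3 2,3-dihydroxy-5-methylbenzaldehyde
Product: 4 3-(benzyloxy)-2-hydroxy-5-methylbenzaldehyde
Conditions: NaH (2.2 equiv), DMSO, rt; BnBr (1.0 equiv)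
Reagents that add atoms: benzyl bromide, BrCc1ccccc1
Why: In the dianion the 2-phenoxide is delocalised into and chelated by the formyl group, so the Williamson etherification should occur at the more nucleophilic 3-oxygen, as is established for 2,3-dihydroxybenzaldehyde.

Step 4
Reactants: 4 3-(benzyloxy)-2-hydroxy-5-methylbenzaldehyde
Product: 5 2-(benzyloxy)-6-(hydroxymethyl)-4-methylphenol
Conditions: NaBH4, MeOH/THF, 0 °C
Reagents that add atoms: none
Why: Borohydride reduction of an aryl aldehyde, with no other reducible group present.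

Step 5
Reactants: 5 2-(benzyloxy)-6-(hydroxymethyl)-4-methylphenol
Product: 6 2-(benzyloxy)-6-({[tert-butyl(dimethyl)silyl]oxy}methyl)-4-methylphenol
Conditions: TBSCl (1.05 equiv), imidazole, CH2Cl2, 0 °C
Reagents that add atoms: tert-butyldimethylsilyl chloride (TBSCl), CC(C)(C)[Si](C)(C)Cl
Why: The primary benzylic hydroxyl silylates faster than the flanked, hydrogen-bonded phenol, and silicon is thermodynamically better placed on the alkyl oxygen because the phenoxide is the more stable anion.

Step 6
Reactants: 7 dibenzyl propanedioate (dibenzyl malonate); 8 (2E)-3-ethoxyprop-2-enoyl chloride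
Product: 9 dibenzyl 2-[(2E)-3-ethoxyprop-2-enoyl]propanedioate
Conditions: MgCl2, Et3N, MeCN, 0 °C → rt; cold aq. HCl
Reagents that add atoms: none
Why: Soft enolisation with MgCl2/Et3N gives the chelated magnesium malonate enolate, which undergoes C-acylation by the acid chloride at its carbonyl carbon, a standard malonate acylation.

Step 7
Reactants: 9 dibenzyl 2-[(2E)-3-ethoxyprop-2-enoyl]propanedioate
Product: 11 benzyl 4-hydroxy-2-oxo-2H-pyran-3-carboxylate, via dibenzyl 2-(3-oxopropanoyl)propanedioate 10 (not isolated)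
Conditions: TFA, H2O, CH2Cl2, 0 °C → rt
Reagents that add atoms: water, O
Why: Acid-catalysed hydrolysis of the vinylogous ester (conjugate addition of water, loss of ethanol) unmasks tricarbonyl compound 10, whose terminal enol lactonises onto one benzyl ester in the classical tricarbonyl to 4-hydroxy-2-pyranone cyclisation.

Step 8
Reactants: 11 benzyl 4-hydroxy-2-oxo-2H-pyran-3-carboxylate
Product: 12 benzyl 4-{[(4-methylphenyl)sulfonyl]oxy}-2-oxo-2H-pyran-3-carboxylate
Conditions: TsCl, Et3N, CH2Cl2, 0 °C
Reagents that add atoms: 4-methylbenzenesulfonyl chloride (TsCl), Cc1ccc(cc1)S(=O)(=O)Cl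
Why: O-sulfonylation of the acidic vinylogous carboxylic acid hydroxyl, as is routine for 4-hydroxy-2-pyranones.

Step 9
Reactants: 12 benzyl 4-{[(4-methylphenyl)sulfonyl]oxy}-2-oxo-2H-pyran-3-carboxylate; 6 2-(benzyloxy)-6-({[tert-butyl(dimethyl)silyl]oxy}methyl)-4-methylphenol
Product: 13 benzyl 4-[2-(benzyloxy)-6-({[tert-butyl(dimethyl)silyl]oxy}methyl)-4-methylphenoxy]-2-oxo-2H-pyran-3-carboxylate
Conditions: Cs2CO3, MeCN, 0 °C → rt
Reagents that add atoms: none
Why: Addition–elimination (vinylogous acyl substitution): the phenoxide adds at C4, which is β to both the lactone and the ester carbonyl, and tosylate leaves, a pathway at a planar sp2 carbon that should accept the doubly ortho-substituted phenoxide.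

Step 10
Reactants: 14 3-hydroxy-3-methylbutanoic acid
Product: 15 3-hydroxy-N-methoxy-N,3-dimethylbutanamide
Conditions: MeNHOMe·HCl, EDC·HCl, HOBt (cat.), i-Pr2NEt, CH2Cl2, 0 °C → rt
Reagents that add atoms: N,O-dimethylhydroxylamine hydrochloride, Cl.CNOC
Why: Carbodiimide-mediated amide coupling, in which the unreactive tertiary hydroxyl does not compete with the amine.

Step 11
Reactants: 15 3-hydroxy-N-methoxy-N,3-dimethylbutanamide
Product: 16 N-methoxy-N,3-dimethyl-3-[(triethylsilyl)oxy]butanamide
Conditions: TESOTf, 2,6-lutidine, CH2Cl2, 0 °C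
Reagents that add atoms: triethylsilyl trifluoromethanesulfonate (TESOTf), CC[Si](CC)(CC)OS(=O)(=O)C(F)(F)F
Why: A silyl triflate with a hindered pyridine base silylates tertiary alcohols reliably, and the ether keeps this oxygen from adding to the ynone or the ynol ether later.

Step 12
Reactants: 16 N-methoxy-N,3-dimethyl-3-[(triethylsilyl)oxy]butanamide; 17 2-chloro-1,1-dimethoxyethane
Product: 20 1-methoxy-5-methyl-5-[(triethylsilyl)oxy]hex-1-yn-3-one, via lithium methoxyacetylide 18 (not isolated), via lithium hemiaminal adduct 19 (not isolated)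
Conditions: 17, LiNEt2 (from n-BuLi, Et2NH), THF, 0 °C; 16, −78 → −30 °C; inverse quench into cold aq. citric acid
Reagents that add atoms: none
Why: Two eliminations and a deprotonation convert the chloroacetal into acetylide 18, which adds once to the amide (Weinreb ketone synthesis) because chelated adduct 19 survives until the acidic inverse quench, which also protonates the amines before they can add to the ynone.

Step 13
Reactants: 20 1-methoxy-5-methyl-5-[(triethylsilyl)oxy]hex-1-yn-3-one
Product: 21 (3R)-1-methoxy-5-methyl-5-[(triethylsilyl)oxy]hex-1-yn-3-ol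
Conditions: RuCl[(R,R)-TsDPEN](p-cymene) (2 mol %), KOH (2 mol %), i-PrOH, rt
Reagents that add atoms: none
Why: Noyori asymmetric transfer hydrogenation of an α,β-acetylenic ketone, in which the alkynyl group takes the place of the aryl group of aryl ketones, so the (R,R)-catalyst should deliver hydride to the face that gives the R carbinol under neutral conditions that spare the ynol ether.

Step 14
Reactants: 21 (3R)-1-methoxy-5-methyl-5-[(triethylsilyl)oxy]hex-1-yn-3-ol
Product: 22 (3R)-3-{[tert-butyl(dimethyl)silyl]oxy}-1-methoxy-5-methyl-5-[(triethylsilyl)oxy]hex-1-yne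
Conditions: TBSCl, imidazole, DMF, rt
Reagents that add atoms: tert-butyldimethylsilyl chloride (TBSCl), CC(C)(C)[Si](C)(C)Cl
Why: Imidazole-buffered silylation of a secondary alcohol avoids the acid that would trigger Meyer–Schuster rearrangement of the alkoxy propargylic alcohol and does not touch the stereocenter.

Step 15
Reactants: 13 benzyl 4-[2-(benzyloxy)-6-({[tert-butyl(dimethyl)silyl]oxy}methyl)-4-methylphenoxy]-2-oxo-2H-pyran-3-carboxylate; 22 (3R)-3-{[tert-butyl(dimethyl)silyl]oxy}-1-methoxy-5-methyl-5-[(triethylsilyl)oxy]hex-1-yne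
Product: 24 benzyl 6-[2-(benzyloxy)-6-({[tert-butyl(dimethyl)silyl]oxy}methyl)-4-methylphenoxy]-3-[(1R)-1-{[tert-butyl(dimethyl)silyl]oxy}-3-methyl-3-[(triethylsilyl)oxy]butyl]-2-methoxybenzoate, via bridged bicyclic lactone 23 (not isolated)
Conditions: 22 (1.5 equiv), PhMe, 110 °C, sealed tube
Reagents that add atoms: none
Why: The methoxyalkyne is the electron-rich 2π partner and the pyranone, made electron-poor by the C3 ester and the lactone carbonyl, the 4π partner of an inverse-electron-demand Diels–Alder reaction; the chain-bearing alkyne carbon (the nucleophilic end of the ynol ether) should bond to the unsubstituted, electrophilic C6 and the methoxy-bearing carbon to C3, probably asynchronously, to give bridged lactone 23. Retro-Diels–Alder loss of CO2 from 23 is expected to be fast at this temperature and delivers the benzoate irreversibly. The closest known reactions are the cycloaddition and decarboxylation of 3-alkoxycarbonyl-2-pyranones with ynamines and ketene acetals, which give benzoates with the heteroatom next to the ester. Ring A is closed by an intermolecular (4+2) cycloaddition that forms C1–C2 and C3–C4 in one operation, followed by cycloreversion; no stereocenter is created in 24, since the bridgehead centers of 23 vanish on aromatisation, and the silyloxy-bearing carbon has no acidic hydrogen and keeps its R configuration. The step needs regioselectivity (methoxy ortho to the ester), secured by this polarity match and by the preference of the bulkier alkyne terminus for the CH end of the diene, and it needs the ynol ether to survive heating, secured because a methyl ynol ether has no β-hydrogen for retro-ene fragmentation to a ketene.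

Step 16
Reactants: 24 benzyl 6-[2-(benzyloxy)-6-({[tert-butyl(dimethyl)silyl]oxy}methyl)-4-methylphenoxy]-3-[(1R)-1-{[tert-butyl(dimethyl)silyl]oxy}-3-methyl-3-[(triethylsilyl)oxy]butyl]-2-methoxybenzoate
Product: 25 6-[2-({[tert-butyl(dimethyl)silyl]oxy}methyl)-6-hydroxy-4-methylphenoxy]-3-[(1R)-1-{[tert-butyl(dimethyl)silyl]oxy}-3-methyl-3-[(triethylsilyl)oxy]butyl]-2-methoxybenzoic acid
Conditions: H2 (1 atm), 10% Pd/C, EtOAc, rt
Reagents that add atoms: none
Why: Hydrogenolysis cleaves the benzyl ester and the aryl benzyl ether at their O–CH2 bonds regardless of crowding at the carbonyl, while the silyl-protected benzylic oxygens and the diaryl ether should be inert in ethyl acetate.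

Step 17
Reactants: 25 6-[2-({[tert-butyl(dimethyl)silyl]oxy}methyl)-6-hydroxy-4-methylphenoxy]-3-[(1R)-1-{[tert-butyl(dimethyl)silyl]oxy}-3-methyl-3-[(triethylsilyl)oxy]butyl]-2-methoxybenzoic acid
Product: 26 3-[(1R)-1,3-dihydroxy-3-methylbutyl]-6-[2-hydroxy-6-(hydroxymethyl)-4-methylphenoxy]-2-methoxybenzoic acid (CNP0452050.1)
Conditions: TBAF, AcOH, THF, 0 → 40 °C; aq. citric acid (pH 4), EtOAc
Reagents that add atoms: none
Why: Fluoride-mediated cleavage of the three Si–O bonds under buffered, non-acidic conditions avoids ionisation of the electron-rich benzylic carbinol, so the R center is kept.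

**Compound list**
1 | 2-methoxy-4-methylphenol (creosol) | COc1cc(C)ccc1O | starting material
2 | 2-hydroxy-3-methoxy-5-methylbenzaldehyde | COc1cc(C)cc(C=O)c1O | intermediate
3 | 2,3-dihydroxy-5-methylbenzaldehyde | O=Cc1cc(C)cc(O)c1O | intermediate
4 | 3-(benzyloxy)-2-hydroxy-5-methylbenzaldehyde | O=Cc1cc(C)cc(OCc2ccccc2)c1O | intermediate
5 | 2-(benzyloxy)-6-(hydroxymethyl)-4-methylphenol | Cc1cc(CO)c(O)c(OCc2ccccc2)c1 | intermediate
6 | 2-(benzyloxy)-6-({[tert-butyl(dimethyl)silyl]oxy}methyl)-4-methylphenol | Cc1cc(CO[Si](C)(C)C(C)(C)C)c(O)c(OCc2ccccc2)c1 | intermediate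
7 | dibenzyl propanedioate (dibenzyl malonate) | O=C(CC(=O)OCc1ccccc1)OCc1ccccc1 | starting material
8 | (2E)-3-ethoxyprop-2-enoyl chloride | CCO/C=C/C(Cl)=O | starting material
9 | dibenzyl 2-[(2E)-3-ethoxyprop-2-enoyl]propanedioate | CCO/C=C/C(=O)C(C(=O)OCc1ccccc1)C(=O)OCc1ccccc1 | intermediate
10 | dibenzyl 2-(3-oxopropanoyl)propanedioate | O=CCC(=O)C(C(=O)OCc1ccccc1)C(=O)OCc1ccccc1 | intermediate (not isolated)
11 | benzyl 4-hydroxy-2-oxo-2H-pyran-3-carboxylate | O=C(OCc1ccccc1)C1=C(O)C=COC1=O | intermediate
12 | benzyl 4-{[(4-methylphenyl)sulfonyl]oxy}-2-oxo-2H-pyran-3-carboxylate | Cc1ccc(cc1)S(=O)(=O)OC1=C(C(=O)OCc2ccccc2)C(=O)OC=C1 | intermediate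
13 | benzyl 4-[2-(benzyloxy)-6-({[tert-butyl(dimethyl)silyl]oxy}methyl)-4-methylphenoxy]-2-oxo-2H-pyran-3-carboxylate | O=C(OCc1ccccc1)C1=C(Oc2c(OCc3ccccc3)cc(C)cc2CO[Si](C)(C)C(C)(C)C)C=COC1=O | intermediate
14 | 3-hydroxy-3-methylbutanoic acid | CC(C)(O)CC(=O)O | starting material
15 | 3-hydroxy-N-methoxy-N,3-dimethylbutanamide | CON(C)C(=O)CC(C)(C)O | intermediate
16 | N-methoxy-N,3-dimethyl-3-[(triethylsilyl)oxy]butanamide | CON(C)C(=O)CC(C)(C)O[Si](CC)(CC)CC | intermediate
17 | 2-chloro-1,1-dimethoxyethane (chloroacetaldehyde dimethyl acetal) | COC(CCl)OC | starting material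
18 | lithium methoxyacetylide | [Li]C#COC | intermediate (not isolated)
19 | lithium 1-methoxy-3-[methoxy(methyl)amino]-5-methyl-5-[(triethylsilyl)oxy]hex-1-yn-3-olate (hemiaminal adduct, configuration at C3 undefined) | COC#CC(O[Li])(N(C)OC)CC(C)(C)O[Si](CC)(CC)CC | intermediate (not isolated)
20 | 1-methoxy-5-methyl-5-[(triethylsilyl)oxy]hex-1-yn-3-one | COC#CC(=O)CC(C)(C)O[Si](CC)(CC)CC | intermediate
21 | (3R)-1-methoxy-5-methyl-5-[(triethylsilyl)oxy]hex-1-yn-3-ol | COC#C[C@H](O)CC(C)(C)O[Si](CC)(CC)CC | intermediate
22 | (3R)-3-{[tert-butyl(dimethyl)silyl]oxy}-1-methoxy-5-methyl-5-[(triethylsilyl)oxy]hex-1-yne | COC#C[C@H](O[Si](C)(C)C(C)(C)C)CC(C)(C)O[Si](CC)(CC)CC | intermediate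
23 | benzyl 5-[2-(benzyloxy)-6-({[tert-butyl(dimethyl)silyl]oxy}methyl)-4-methylphenoxy]-7-[(1R)-1-{[tert-butyl(dimethyl)silyl]oxy}-3-methyl-3-[(triethylsilyl)oxy]butyl]-8-methoxy-3-oxo-2-oxabicyclo[2.2.2]octa-5,7-diene-4-carboxylate (two bridgehead diastereomers) | O=C1OC2C=C(Oc3c(OCc4ccccc4)cc(C)cc3CO[Si](C)(C)C(C)(C)C)C1(C(=O)OCc5ccccc5)C(OC)=C2[C@H](O[Si](C)(C)C(C)(C)C)CC(C)(C)O[Si](CC)(CC)CC | intermediate (not isolated)
24 | benzyl 6-[2-(benzyloxy)-6-({[tert-butyl(dimethyl)silyl]oxy}methyl)-4-methylphenoxy]-3-[(1R)-1-{[tert-butyl(dimethyl)silyl]oxy}-3-methyl-3-[(triethylsilyl)oxy]butyl]-2-methoxybenzoate | COc1c([C@H](O[Si](C)(C)C(C)(C)C)CC(C)(C)O[Si](CC)(CC)CC)ccc(Oc2c(OCc3ccccc3)cc(C)cc2CO[Si](C)(C)C(C)(C)C)c1C(=O)OCc1ccccc1 | intermediate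
25 | 6-[2-({[tert-butyl(dimethyl)silyl]oxy}methyl)-6-hydroxy-4-methylphenoxy]-3-[(1R)-1-{[tert-butyl(dimethyl)silyl]oxy}-3-methyl-3-[(triethylsilyl)oxy]butyl]-2-methoxybenzoic acid | COc1c([C@H](O[Si](C)(C)C(C)(C)C)CC(C)(C)O[Si](CC)(CC)CC)ccc(Oc2c(O)cc(C)cc2CO[Si](C)(C)C(C)(C)C)c1C(=O)O | intermediate
26 | 3-[(1R)-1,3-dihydroxy-3-methylbutyl]-6-[2-hydroxy-6-(hydroxymethyl)-4-methylphenoxy]-2-methoxybenzoic acid (CNP0452050.1) | COc1c([C@H](O)CC(C)(C)O)ccc(Oc2c(O)cc(C)cc2CO)c1C(=O)O | target

**Totals**
Total step count: 17. Longest linear sequence: 9 steps (steps 1–5, 9, 15, 16, 17).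

**Steps most likely to fail**

Step 15. The aryloxy group at C4 donates into the diene and may slow the cycloaddition until thermal decay or oligomerisation of the ynol ether takes over. The fallback removes the donor before the cycloaddition and forms the diaryl ether afterwards.
- It sets out from 11, which oxalyl bromide and catalytic DMF in CH2Cl2 (Vilsmeier-type deoxybromination) should convert into benzyl 4-bromo-2-oxo-2H-pyran-3-carboxylate F1.
- Heating F1 with 22 in toluene should give, through benzyl 5-bromo-7-[(1R)-1-{[tert-butyl(dimethyl)silyl]oxy}-3-methyl-3-[(triethylsilyl)oxy]butyl]-8-methoxy-3-oxo-2-oxabicyclo[2.2.2]octa-5,7-diene-4-carboxylate F2, which is not isolated, and loss of CO2, benzyl 6-bromo-3-[(1R)-1-{[tert-butyl(dimethyl)silyl]oxy}-3-methyl-3-[(triethylsilyl)oxy]butyl]-2-methoxybenzoate F3.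
- An Ullmann ether synthesis of F3 with phenol 6 (CuI, picolinic acid, K3PO4, DMSO, 90 °C), a protocol suited to hindered phenols and ortho-substituted aryl halides, should then form the diaryl ether and come back to the route at 24.

Step 13. The methoxy group donates through the alkyne into the carbonyl, so hydride transfer may be slow and conjugate addition of 2-propanol to the alkoxy ynone or poor facial selectivity may intervene. The fallback replaces asymmetric catalysis by resolution.
- It sets out from 20; Luche reduction (NaBH4, CeCl3·7H2O, MeOH, −78 °C) should give rac-1-methoxy-5-methyl-5-[(triethylsilyl)oxy]hex-1-yn-3-ol F4.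
- Kinetic resolution with Burkholderia cepacia lipase and vinyl acetate in MTBE is expected, by the usual size rule for lipase acylation of secondary alcohols with the slim methoxyethynyl group as the smaller substituent, to acetylate the S enantiomer to (3S)-1-methoxy-5-methyl-5-[(triethylsilyl)oxy]hex-1-yn-3-yl acetate F5.
- The R alcohol left unacylated is 21, where the route is rejoined.

Step 9. The doubly ortho-substituted phenoxide may attack sulfur of the tosylate (sulfonyl transfer) or C6 of the pyranone (ring opening) instead of C4. The fallback uses an electrophile whose leaving group offers no second site of attack.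
- It sets out from 11; oxalyl chloride and catalytic DMF in CH2Cl2 should give benzyl 4-chloro-2-oxo-2H-pyran-3-carboxylate F6.
- Addition–elimination of 6 on F6 with K2CO3 in MeCN should displace chloride and return to the route at 13.

**Further compounds**
F1 | step 15 | benzyl 4-bromo-2-oxo-2H-pyran-3-carboxylate | O=C(OCc1ccccc1)C1=C(Br)C=COC1=O
F2 | step 15 | benzyl 5-bromo-7-[(1R)-1-{[tert-butyl(dimethyl)silyl]oxy}-3-methyl-3-[(triethylsilyl)oxy]butyl]-8-methoxy-3-oxo-2-oxabicyclo[2.2.2]octa-5,7-diene-4-carboxylate | O=C1OC2C=C(Br)C1(C(=O)OCc3ccccc3)C(OC)=C2[C@H](O[Si](C)(C)C(C)(C)C)CC(C)(C)O[Si](CC)(CC)CC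
F3 | step 15 | benzyl 6-bromo-3-[(1R)-1-{[tert-butyl(dimethyl)silyl]oxy}-3-methyl-3-[(triethylsilyl)oxy]butyl]-2-methoxybenzoate | COc1c([C@H](O[Si](C)(C)C(C)(C)C)CC(C)(C)O[Si](CC)(CC)CC)ccc(Br)c1C(=O)OCc1ccccc1
F4 | step 13 | rac-1-methoxy-5-methyl-5-[(triethylsilyl)oxy]hex-1-yn-3-ol | COC#CC(O)CC(C)(C)O[Si](CC)(CC)CC
F5 | step 13 | (3S)-1-methoxy-5-methyl-5-[(triethylsilyl)oxy]hex-1-yn-3-yl acetate | COC#C[C@@H](OC(C)=O)CC(C)(C)O[Si](CC)(CC)CC
F6 | step 9 | benzyl 4-chloro-2-oxo-2H-pyran-3-carboxylate | O=C(OCc1ccccc1)C1=C(Cl)C=COC1=O
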